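Seconds are the unit for these flasks, and the aim is the set-up that gives the most target.

in all of them: free catalyst 0.54 mM

|  | starting material | remark | time |
|---|---|---|---|
| zeta | 27 mM | one stirred flow tank at steady state, fed with the mixture as stated, mean residence time 250 min |  |
| theta | 27 mM (fed, over 25.0 min) | a stirred flask in which starting material is dosed at a steady rate over 25.0 min without added volume, worked up at 25 min | 25 min |
| epsilon | 27 mM | a single well-mixed tank run continuously and read at steady state, 25 min in it on average |  |
| alpha | 27 mM | a closed flask charged with all of it at once and left for 25 min | 25 min |

    free catalyst → spent catalyst (k1 = 5.5 × 10⁻⁴ s⁻¹)
    catalyst intermediate A → catalyst intermediate B (k2 = 0.15 s⁻¹)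
    2 starting material → self-condensation product (k3 = 0.23 M⁻¹ s⁻¹)
    starting material + free catalyst → catalyst intermediate A (k4 = 25 M⁻¹ s⁻¹)
    catalyst intermediate B ⇌ free catalyst + target (K5 = 0.011 M, k5 = 0.80 s⁻¹)

* the set-up with the highest amount of target at the outlet or at the end, in percent of the starting material put in ("none" if the first two lie within 2 percentage points) (zeta / theta / epsilon / alpha / none)
* amount of target at the outlet or at the end, in percent of the starting material put in, zeta
* amount of target at the outlet or at the end, in percent of the starting material put in, theta
* amount of target at the outlet or at the end, in percent of the starting material put in, epsilon
* amount of target at the outlet or at the end, in percent of the starting material put in, alpha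

- in percentages every species weighs as the starting material in it: one self-condensation product counts as two
- where a step has two of a species, its rate is k times that concentration squared, and two are used at each turn
- the stated concentrations are those of everything mixed, before any reaction; amounts are the same in each set-up
- the feed brings no volume worth counting
- run time (theta): 25 min

**The ladder.** The rungs span 3.16 powers of ten. Catalyst intermediate B releases target with a half-life of 0.866 s, and catalyst intermediate A moves on with one of 4.62 s. Capture of starting material at full free catalyst has a half-life of 51.3 s, self-condensation in alpha a first half-life of 80.5 s, and catalyst death one of 1260 s. Because the intermediates turn over faster than starting material falls by capture, we treat the round as steady. We set aside catalyst death and target rebinding.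

**Even level.** Each turn holds a catalyst for 7.92 s, and at high starting material the conversion of catalyst intermediate A is the rate-limiting step. The round therefore tops out at 4.09 mM min⁻¹, while self-condensation at the alpha charge uses 20.1 mM min⁻¹, which is faster. The round reaches half its top speed at 5.05 mM. Our rule is the even level, 9.91 mM, the starting material level at which round and self-condensation consume equally. With catalyst death and rebinding set aside, the selectivity at any level is then one over one plus level times (level plus 5.05 mM), divided by the same product at the even level.

**By hand.** Alpha sweeps down from its charge, so we sample its share at two levels. The share is 65.1 % at 6.75 mM and 22.4 % at 20.2 mM, and their mean gives 43.7 %. With the catalyst held fresh, the round takes up the feeds of the other set-ups at estimated levels of 0.137 mM in zeta and 1.81 mM in epsilon and theta. Scoring shares at those levels puts zeta first. Theta and epsilon tie in that score. These scores keep the catalyst fresh, yet the zeta residence time is 8.25 catalyst lifetimes, so we commit to the order and to no yield for those set-ups.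

**The forecast.** It names zeta, with 69 % for zeta, 64 % for theta, 61 % for epsilon and 41 % for alpha, on the ground that dosing or a well-mixed tank “holds the starting material at a few mM, where the catalyst wins”.

**The result.** The simulation gives zeta as best, with 68.8 % for zeta, 65.0 % for theta, 60.4 % for epsilon and 42.7 % for alpha.

**The neighbour.** Alpha was charged at 2.72 even levels, and our share stands 1.1 percentage points above its reading. In alpha, 82 % of the capture turnover lay behind it at 5.00 min, inside the catalyst-death half-life of 21.0 min. The neighbouring flask is alpha with 68 mM of starting material, or 6.86 even levels. Its shares are 28.3 % at 17.0 mM and 4.93 % at 51.0 mM, so the same rule gives 16.6 %. That flask gave 20.4 % of target, with 0.011 % of its starting material left.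

All constants stand for no real mixture.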